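## Structural features

Target 24 is a sesquiterpene coumarin ether. A drimane-type decalin carries a C11 methylene on C9, and that methylene is joined through an ether oxygen to C7 of a coumarin. Drimane numbering is used for all atoms, including the bicyclic intermediates: ring A is C1–C5 and C10, ring B is C5–C10, and the rings share the C5–C10 bond. Ring A holds the C3 ketone beside the quaternary gem-dimethyl carbon C4; ring B holds the C7=C8 alkene with the C8 methyl. The three stereocentres C5, C10 and C9 are contiguous and (5S,9R,10S): H5, the angular C10 methyl and H9 lie on one face, so the fusion is cis and C11 is anti to the angular methyl. The fragile groups are the coumarin lactone (hydroxide, hydrides, organometallics), the C7=C8 alkene (can migrate in strong acid) and the ketone, which can enolise only toward C2. The real difficulty is the quaternary stereocentre C10, flanked by the tertiary centres C5 and C9 and close to quaternary C4, in a cis fusion that cannot be reached by equilibration because neither C5 nor C10 can epimerise. The key step uses the array O=C3–C2–C1–C10 with unsaturation placed at C8–C9. This is an oxy-Cope product pattern, and the six carbons C3, C4, C5, C10, C9 and C8 carry the oxygen and ring methyls of 2,4,6-trimethylphenol plus one extra methyl on C4.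

## Logic of the disconnections

24 ⇒ 23: the C3 carbonyl is traced back to its dioxolane. No skeletal bond is cut; the reason is that C3 must be masked through the hydride-base and organolithium steps. The forward hydrolysis must spare the lactone, the aryl ether and the alkene.

23 ⇒ 21 + 22: the C11–O(aryl) bond is cut. This keeps the lactone out of all basic and organometallic chemistry and reduces the terpenoid half to a primary alcohol. The forward etherification must work at a β-branched primary carbon without touching C9.

21 ⇒ 19 (through 20): the C9–C11 bond is cut and the alkene is moved back from C7–C8 to C8–C9. C11 then comes from a group on the C7 oxygen, so the C9 configuration is derived from C7 and no external nucleophile has to approach the carbon next to C10. The forward [2,3] shift is suprafacial, so the C7 oxygen must lie on the face anti to the C10 methyl.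

19 ⇒ 17 ⇒ 15: the O–CH2Sn bond is cut, then the C7–O bond is cut with inversion. The cycloaddition used earlier delivers the C7 epimer with oxygen on the face of the C10 methyl, so one clean SN2 inversion at the allylic carbon is the price of that endo preference.

15 ⇒ 14 ⇒ 13: the C7 silyl group is restored and the C3 dioxolane is returned to the ketone. These are protecting-group changes only; the forward ketalisation must occur at a hindered ketone without ionising the allylic silyl ether.

13 ⇒ 10 (through 12 and 11): the C1–C10 bond is cut and the C3–C8 bond re-formed. Ring A and the quaternary stereocentre C10 disappear, and the decalin becomes a bicyclo[2.2.2]octenol that is a [4+2] adduct. The forward step needs the vinyl group syn to the C9=C10 bridge and an alkoxide that rearranges without fragmenting.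

10 ⇒ 8 + 9: the C2–C3 bond is cut. This removes the tertiary carbinol and leaves a non-enolisable ketone; the forward addition must overcome two α-quaternary carbons and come from the alkene face.

8 ⇒ 7 ⇒ 6: the silyl group is removed and the single enantiomer is traced to the racemate. Absolute configuration enters at the first chiral intermediate, so no later material is discarded; the forward resolution must distinguish the two enantiomers of a hindered secondary alcohol.

6 ⇒ 3 + 4 (through 5): the C5–C6 and C7–C8 bonds are cut ([4+2]). All remaining stereocentres vanish and two achiral partners result. The forward cycloaddition must place the oxygenated carbon on C8 and the oxygen syn to the new alkene.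

3 ⇒ 1 (through 2): the bond from C4 to its second methyl is cut. This returns to an aromatic starting material; the forward step must alkylate at the ortho carbon and not at oxygen or the para carbon.

## Other disconnections considered

Alternative 1: The cut goes through C4–C5 and C1–C10, splitting ring A into the silyloxydiene A2 and 2,6-dimethyl-1,4-benzoquinone A1.
- **Forward step:** a cationic chiral oxazaborolidine Lewis acid would promote the [4+2] addition to give the cis-fused enedione A3.
- **In favour:** both partners are achiral and simple; the cis fusion and absolute configuration at C5 and C10 would come from a catalyst; ring B arrives with the C8 methyl and C7–C8 unsaturation.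
- **Against:** A2 carries two methyls on the terminus that must bond to C5, so its s-cis conformer has an inside methyl and should be a slow diene. The required regiochemistry needs activation through the C9 carbonyl, which is buttressed by both methyls, while the unhindered C6 carbonyl is the likelier binding site and would direct C4 to C10. After the cycloaddition the C6 oxygen must be removed and the C9 oxygen exchanged for hydrogen and C11 with control of C9, among three carbonyl groups.
- **Comparison:** on structure the chosen plan delivers exactly the C3 ketone and a C7–O/C8=C9 handle for C11, whereas A3 has the wrong oxidation pattern. On mechanism the alternative is intermolecular and catalyst-controlled, the chosen shift intramolecular and framework-controlled. On step economy the alternative is better up to the decalin and discards no enantiomer, but the corrections after A3 should cost at least as many steps as the chosen plan spends after its key step.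

Alternative 2: The cut is C4–C5 alone, giving the 4,4-disubstituted cyclohexadienone A4 with a tetrasubstituted enol silane on its side chain.
- **Forward step:** a confined chiral imidodiphosphorimidate acid, acting as a silylium-type Lewis acid, would direct C4 onto C5 of one enantiotopic enone arm to give diketone A5.
- **In favour:** the closure is intramolecular and six-membered, the cis fusion is enforced, and the C3 ketone is formed directly. It equals the chosen plan in relying on an intramolecular key event and is better in setting C5 and C10 catalytically without a resolution.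
- **Against:** A5 lacks the C8 methyl and C11 and has a C7 ketone. A C11 unit must still be added to C9 beside quaternary C10 and on the face of ring A, C8 must be methylated, and C7=O must become the C7=C8 alkene, all beside a second ketone. A4 needs a regiodefined tetrasubstituted enol silane, and arm selection on this substrate type would be a new use of the catalyst class.
- **Comparison:** on structure the chosen plan fixes C9 by intramolecular transfer from C7, whereas here C9 is set late and intermolecularly. On mechanism the alternative has the better absolute control. On step economy the two are expected to be similar.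

Alternative 3: The cut goes through C5–C6 and C9–C10, splitting ring B into the (E)-silyloxydiene A7, which carries C11 as a protected alcohol, and the ring-A dienone A6.
- **Forward step:** a cationic chiral oxazaborolidine Lewis acid would promote endo [4+2] addition to the C5=C10 double bond to give A8.
- **In favour:** C5, C10 and C9 and both ring-B bonds would be set in one catalytic step with C11 in place, and the C7 silyl enol ether maps onto the C7=C8 alkene. In stereocentres and bonds per step it is better than the chosen plan, and it is probably the shortest route.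
- **Against:** the dienophile is α-methylated, its β-carbon C5 is neopentylic, and the vinylogous ester donates into the same carbonyl, so low reactivity is expected. The C9–C10 bond joins a substituted diene terminus to a carbon that becomes quaternary. Afterwards the C1 oxygen, flanked by C10, must be removed and the vinylogous ester turned into the C3 ketone.
- **Comparison:** on structure it is the most direct. On mechanism it depends on intermolecular bond formation at two hindered carbons, while the chosen shift forms one bond inside a rigid bicycle. On step economy it is better if the cycloaddition works; the chosen plan is preferred for the reliability of its key step.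

Key step: step 6

Assumption: the lipase is taken to follow the empirical size rule for secondary alcohols (large group = quaternary bridgehead side), so the (7R) alcohol is acetylated and the (7S) alcohol 7 is left; racemates are written as both enantiomers joined by a dot.

## Route

Step 1
Reactants: 1 2,4,6-trimethylphenol (mesitol)
Product: 3 2,4,6,6-tetramethylcyclohexa-2,4-dien-1-one, via lithium 2,4,6-trimethylphenoxide 2 (not isolated)
Conditions: n-BuLi (1.0 equiv), toluene, 0 °C; MeI (6 equiv), sealed vessel, 110 °C, dark; distillation
Reagents that add atoms: methyl iodide, CI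
Why: Dearomatising C-alkylation of a phenoxide; the aggregated lithium salt in a non-polar solvent shields oxygen and directs MeI to an ortho carbon, and the blocked ortho position cannot re-aromatise. The anisole and the para-methylated 2,5-dienone are the expected by-products and should be removable by distillation.

Step 2
Reactants: 3 2,4,6,6-tetramethylcyclohexa-2,4-dien-1-one; 4 trimethyl(vinyloxy)silane
Product: 6 rac-(1S,4S,7S)-7-hydroxy-1,3,3,5-tetramethylbicyclo[2.2.2]oct-5-en-2-one (hydroxyl syn to the alkene bridge), via racemic 7-trimethylsilyloxy cycloadduct 5 (not isolated)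
Conditions: 4 (8 equiv, neat), BHT (1 mol %), sealed tube, 130 °C, dark; then citric acid, MeOH, rt
Reagents that add atoms: none
Why: Inverse-electron-demand Diels–Alder reaction of a cyclohexa-2,4-dienone with an enol ether; the nucleophilic CH2 bonds to the electrophilic terminus C5 and the oxygenated carbon to the methyl-bearing terminus C8, and the endo transition state places oxygen syn to the new C9=C10 bridge. Acidic methanolysis frees the alcohol without base, so the β-hydroxy ketone is never exposed to retro-aldol conditions.

Step 3
Reactants: 6 rac-(1S,4S,7S)-7-hydroxy-1,3,3,5-tetramethylbicyclo[2.2.2]oct-5-en-2-one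
Product: 7 (1S,4S,7S)-7-hydroxy-1,3,3,5-tetramethylbicyclo[2.2.2]oct-5-en-2-one
Conditions: immobilised Burkholderia cepacia lipase, vinyl acetate (3 equiv), MTBE, 35 °C, stopped just past half conversion; chromatography
Reagents that add atoms: none
Why: Lipase-catalysed kinetic resolution by irreversible transesterification; with the quaternary bridgehead as the large group and C6H2 as the medium group, the (7R) alcohol should be acetylated and the (7S) alcohol should remain. Running slightly past half conversion should raise the enantiomeric purity of the recovered alcohol.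

Step 4
Reactants: 7 (1S,4S,7S)-7-hydroxy-1,3,3,5-tetramethylbicyclo[2.2.2]oct-5-en-2-one
Product: 8 (1S,4S,7S)-7-(tert-butyldimethylsilyloxy)-1,3,3,5-tetramethylbicyclo[2.2.2]oct-5-en-2-one
Conditions: TBSOTf (1.3 equiv), 2,6-lutidine (2 equiv), CH2Cl2, −78 → 0 °C
Reagents that add atoms: tert-butyldimethylsilyl trifluoromethanesulfonate, CC(C)(C)[Si](C)(C)OS(=O)(=O)C(F)(F)F
Why: Silyl triflate silylation of a neopentyl-type secondary alcohol; the ketone has no α-hydrogen and cannot form a silyl enol ether, and the amine base is too weak to trigger retro-aldol cleavage.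

Step 5
Reactants: 8 (1S,4S,7S)-7-(tert-butyldimethylsilyloxy)-1,3,3,5-tetramethylbicyclo[2.2.2]oct-5-en-2-one; 9 vinylmagnesium bromide
Product: 10 (1S,2S,4S,7S)-7-(tert-butyldimethylsilyloxy)-1,3,3,5-tetramethyl-2-vinylbicyclo[2.2.2]oct-5-en-2-ol (vinyl syn to the alkene bridge)
Conditions: CeCl3 (anhydrous, 3 equiv), 9 (3 equiv), THF, −78 → 0 °C; sat. aq. NH4Cl
Reagents that add atoms: none
Why: 1,2-Addition of an organocerium reagent to a hindered, non-enolisable ketone; the face toward the C9=C10 bridge is open, whereas the C6–C7 bridge points its exo hydrogens at the other face. The vinyl group should therefore end up syn to the alkene and the hydroxyl toward the C6–C7 bridge, which sets C3.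

Step 6
Reactants: 10 (1S,2S,4S,7S)-7-(tert-butyldimethylsilyloxy)-1,3,3,5-tetramethyl-2-vinylbicyclo[2.2.2]oct-5-en-2-ol
Product: 13 (4aR,7S,8aS)-7-(tert-butyldimethylsilyloxy)-1,1,4a,6-tetramethyl-3,4,4a,7,8,8a-hexahydronaphthalen-2(1H)-one, via potassium alkoxide 11 (not isolated), via potassium enolate 12 (not isolated)
Conditions: KH (2 equiv), 18-crown-6 (2 equiv), THF, 0 °C → rt; sat. aq. NH4Cl
Reagents that add atoms: none
Why: KH with 18-crown-6 gives the dissociated alkoxide 11, whose oxyanion weakens the C3–C8 bond and triggers a [3,3] sigmatropic (anionic oxy-Cope) shift of the 1,5-diene C1=C2–C3–C8–C9=C10 through the boat-like array enforced by the bicycle; C1 bonds to C10 as C3–C8 breaks, and enolate 12 is protonated at C2 on work-up. The closest known reaction type is the anionic oxy-Cope rearrangement of 2-vinylbicyclo[2.2.2]oct-5-en-2-ols from cyclohexa-2,4-dienone cycloadducts to cis-fused octalones. Ring A closes by this concerted bond exchange: the C1–C10 bond completes a six-membered ring whose other five bonds already exist, so no separate cyclisation mode competes. The one new stereocentre, C10, is controlled by the framework, because C1 can reach C10 only on the alkene face turned toward the C3–C4 bridge. C1 on C10 and C4 on C5 therefore lie on the same face of ring B, and the C10 methyl and H5 share the opposite face (cis fusion, with H5 anti to the new bond); C5 and C7 are untouched. The step needs the vinyl group syn to the C9=C10 bridge, which step 5 secures, and it needs the shift to outrun fragmentation and silyl transfer. The endo C7 silyl ether points away from the C3 oxygen, so an O-to-O silyl shift is out of reach, and the only activated bond is C3–C8, the central bond of the 1,5-diene. Formation of the delocalised enolate should make the shift irreversible.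

Step 7
Reactants: 13 (4aR,7S,8aS)-7-(tert-butyldimethylsilyloxy)-1,1,4a,6-tetramethyl-3,4,4a,7,8,8a-hexahydronaphthalen-2(1H)-one
Product: 14 (4a'R,7'S,8a'S)-7'-(tert-butyldimethylsilyloxy)-1',1',4a',6'-tetramethyl-3',4',4a',7',8',8a'-hexahydro-1'H-spiro[1,3-dioxolane-2,2'-naphthalene]
Conditions: (TMSOCH2)2 (3 equiv), TMSOTf (5 mol %), CH2Cl2, −78 → −20 °C; pyridine quench
Reagents that add atoms: 1,2-bis(trimethylsilyloxy)ethane, C[Si](C)(C)OCCO[Si](C)(C)C
Why: Aprotic silyl-triflate-catalysed ketalisation, driven by formation of hexamethyldisiloxane, should convert the hindered C3 ketone at low temperature without ionising the allylic silyl ether. The dioxolane protects C3 against KH and n-BuLi in steps 10 and 11.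

Step 8
Reactants: 14 (4a'R,7'S,8a'S)-7'-(tert-butyldimethylsilyloxy)-1',1',4a',6'-tetramethyl-3',4',4a',7',8',8a'-hexahydro-1'H-spiro[1,3-dioxolane-2,2'-naphthalene]
Product: 15 (4a'R,7'S,8a'S)-1',1',4a',6'-tetramethyl-3',4',4a',7',8',8a'-hexahydro-1'H-spiro[1,3-dioxolane-2,2'-naphthalen]-7'-ol (hydroxyl on the face of the angular methyl)
Conditions: TBAF (1.5 equiv), THF, rt
Reagents that add atoms: none
Why: Fluoride cleavage of the silyl ether; the ketal and alkene are inert and no stereocentre is touched.

Step 9
Reactants: 15 (4a'R,7'S,8a'S)-1',1',4a',6'-tetramethyl-3',4',4a',7',8',8a'-hexahydro-1'H-spiro[1,3-dioxolane-2,2'-naphthalen]-7'-ol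
Product: 17 (4a'R,7'R,8a'S)-1',1',4a',6'-tetramethyl-3',4',4a',7',8',8a'-hexahydro-1'H-spiro[1,3-dioxolane-2,2'-naphthalen]-7'-ol (hydroxyl anti to the angular methyl), via inverted 4-nitrobenzoate 16 (not isolated)
Conditions: PPh3 (2 equiv), DIAD (2 equiv), 4-nitrobenzoic acid (2 equiv), THF, 0 °C → rt; then MeOH, K2CO3, rt
Reagents that add atoms: 4-nitrobenzoic acid, O=C(O)c1ccc(cc1)[N+](=O)[O-]
Why: Mitsunobu reaction with an acidic carboxylic acid; the oxyphosphonium ion is displaced by SN2 with inversion at C7, because the SN2' terminus C9 is neopentylic. The activated ester is then methanolysed in the same flask, which puts the C7 oxygen on the face where C11 must arrive.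

Step 10
Reactants: 17 (4a'R,7'R,8a'S)-1',1',4a',6'-tetramethyl-3',4',4a',7',8',8a'-hexahydro-1'H-spiro[1,3-dioxolane-2,2'-naphthalen]-7'-ol
Product: 19 tributyl({[(4a'R,7'R,8a'S)-1',1',4a',6'-tetramethyl-3',4',4a',7',8',8a'-hexahydro-1'H-spiro[1,3-dioxolane-2,2'-naphthalen]-7'-yl]oxy}methyl)stannane, via potassium alkoxide 18 (not isolated)
Conditions: KH (1.5 equiv), THF, 0 °C; Bu3SnCH2I (1.5 equiv), 18-crown-6 (0.1 equiv), 0 °C → rt
Reagents that add atoms: (iodomethyl)tributylstannane, CCCC[Sn](CCCC)(CCCC)CI
Why: Williamson etherification of the potassium alkoxide with a primary α-stannyl iodide; the C7 configuration is retained because only the O–H bond is broken.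

Step 11
Reactants: 19 tributyl({[(4a'R,7'R,8a'S)-1',1',4a',6'-tetramethyl-3',4',4a',7',8',8a'-hexahydro-1'H-spiro[1,3-dioxolane-2,2'-naphthalen]-7'-yl]oxy}methyl)stannane
Product: 21 [(4a'S,5'R,8a'S)-1',1',4a',6'-tetramethyl-3',4',4a',5',8',8a'-hexahydro-1'H-spiro[1,3-dioxolane-2,2'-naphthalen]-5'-yl]methanol, via lithiomethyl ether 20 (not isolated)
Conditions: n-BuLi (1.5 equiv), THF, −78 → −30 °C; sat. aq. NH4Cl
Reagents that add atoms: none
Why: Wittig–Still rearrangement; tin–lithium exchange gives the α-alkoxymethyllithium 20, which undergoes a [2,3] sigmatropic shift that is suprafacial over C7–C8–C9. C11 is therefore delivered to C9 on the face that held the C7 oxygen (anti to the C10 methyl), the alkene moves to C7–C8, and the oxygen becomes the primary C11 alkoxide.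

Step 12
Reactants: 21 [(4a'S,5'R,8a'S)-1',1',4a',6'-tetramethyl-3',4',4a',5',8',8a'-hexahydro-1'H-spiro[1,3-dioxolane-2,2'-naphthalen]-5'-yl]methanol; 22 umbelliferone (7-hydroxycoumarin)
Product: 23 7-{[(4a'S,5'R,8a'S)-1',1',4a',6'-tetramethyl-3',4',4a',5',8',8a'-hexahydro-1'H-spiro[1,3-dioxolane-2,2'-naphthalen]-5'-yl]methoxy}-2H-chromen-2-one
Conditions: 22 (1.5 equiv), PPh3 (1.6 equiv), DIAD (1.6 equiv), THF, 0 → 40 °C
Reagents that add atoms: none
Why: Mitsunobu etherification of a primary alcohol with an acidic phenol; the C11–O(aryl) bond forms under neutral conditions that leave the lactone intact, and C9 is not involved.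

Step 13
Reactants: 23 7-{[(4a'S,5'R,8a'S)-1',1',4a',6'-tetramethyl-3',4',4a',5',8',8a'-hexahydro-1'H-spiro[1,3-dioxolane-2,2'-naphthalen]-5'-yl]methoxy}-2H-chromen-2-one
Product: 24 7-{[(1R,4aS,8aS)-2,5,5,8a-tetramethyl-6-oxo-1,4,4a,5,6,7,8,8a-octahydronaphthalen-1-yl]methoxy}-2H-chromen-2-one (CNP0262399.3)
Conditions: PPTS (0.3 equiv), acetone/H2O (9:1), 50 °C
Reagents that add atoms: water, O
Why: Acid-catalysed hydrolysis of the dioxolane, helped by relief of strain next to the quaternary C4; mild aqueous acid should not open the lactone, cleave the aryl ether or move the isolated alkene.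

## Compound list

1 | 2,4,6-trimethylphenol (mesitol) | Cc1cc(C)c(O)c(C)c1 | starting material
2 | lithium 2,4,6-trimethylphenoxide | [Li+].[O-]c1c(C)cc(C)cc1C | intermediate
3 | 2,4,6,6-tetramethylcyclohexa-2,4-dien-1-one | CC1=CC(C)=CC(C)(C)C1=O | intermediate
4 | trimethyl(vinyloxy)silane | C=CO[Si](C)(C)C | starting material
5 | rac-(1S,4S,7S)-1,3,3,5-tetramethyl-7-(trimethylsilyloxy)bicyclo[2.2.2]oct-5-en-2-one (silyloxy syn to the alkene bridge; racemate) | O=C1C(C)(C)[C@H]2C[C@H](O[Si](C)(C)C)[C@]1(C)C=C2C.O=C1C(C)(C)[C@@H]2C[C@@H](O[Si](C)(C)C)[C@@]1(C)C=C2C | intermediate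
6 | rac-(1S,4S,7S)-7-hydroxy-1,3,3,5-tetramethylbicyclo[2.2.2]oct-5-en-2-one (hydroxyl syn to the alkene bridge; racemate) | O=C1C(C)(C)[C@H]2C[C@H](O)[C@]1(C)C=C2C.O=C1C(C)(C)[C@@H]2C[C@@H](O)[C@@]1(C)C=C2C | intermediate
7 | (1S,4S,7S)-7-hydroxy-1,3,3,5-tetramethylbicyclo[2.2.2]oct-5-en-2-one | O=C1C(C)(C)[C@H]2C[C@H](O)[C@]1(C)C=C2C | intermediate
8 | (1S,4S,7S)-7-(tert-butyldimethylsilyloxy)-1,3,3,5-tetramethylbicyclo[2.2.2]oct-5-en-2-one | O=C1C(C)(C)[C@H]2C[C@H](O[Si](C)(C)C(C)(C)C)[C@]1(C)C=C2C | intermediate
9 | vinylmagnesium bromide | C=C[Mg]Br | starting material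
10 | (1S,2S,4S,7S)-7-(tert-butyldimethylsilyloxy)-1,3,3,5-tetramethyl-2-vinylbicyclo[2.2.2]oct-5-en-2-ol (vinyl and silyloxy both syn to the alkene bridge) | C=C[C@]1(O)C(C)(C)[C@H]2C[C@H](O[Si](C)(C)C(C)(C)C)[C@]1(C)C=C2C | intermediate
11 | potassium alkoxide of 10 | [K+].C=C[C@]1([O-])C(C)(C)[C@H]2C[C@H](O[Si](C)(C)C(C)(C)C)[C@]1(C)C=C2C | intermediate
12 | potassium C2=C3 enolate of 13 | [K+].CC1=C[C@@]2(C)CC=C([O-])C(C)(C)[C@H]2C[C@@H]1O[Si](C)(C)C(C)(C)C | intermediate
13 | (4aR,7S,8aS)-7-(tert-butyldimethylsilyloxy)-1,1,4a,6-tetramethyl-3,4,4a,7,8,8a-hexahydronaphthalen-2(1H)-one (cis-fused; C7–O on the face of the angular methyl) | CC1=C[C@@]2(C)CCC(=O)C(C)(C)[C@H]2C[C@@H]1O[Si](C)(C)C(C)(C)C | intermediate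
14 | (4a'R,7'S,8a'S)-7'-(tert-butyldimethylsilyloxy)-1',1',4a',6'-tetramethyl-3',4',4a',7',8',8a'-hexahydro-1'H-spiro[1,3-dioxolane-2,2'-naphthalene] | CC1=C[C@@]2(C)CCC3(OCCO3)C(C)(C)[C@H]2C[C@@H]1O[Si](C)(C)C(C)(C)C | intermediate
15 | (4a'R,7'S,8a'S)-1',1',4a',6'-tetramethyl-3',4',4a',7',8',8a'-hexahydro-1'H-spiro[1,3-dioxolane-2,2'-naphthalen]-7'-ol | CC1=C[C@@]2(C)CCC3(OCCO3)C(C)(C)[C@H]2C[C@@H]1O | intermediate
16 | (4a'R,7'R,8a'S)-1',1',4a',6'-tetramethyl-3',4',4a',7',8',8a'-hexahydro-1'H-spiro[1,3-dioxolane-2,2'-naphthalen]-7'-yl 4-nitrobenzoate | CC1=C[C@@]2(C)CCC3(OCCO3)C(C)(C)[C@H]2C[C@H]1OC(=O)c1ccc(cc1)[N+](=O)[O-] | intermediate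
17 | (4a'R,7'R,8a'S)-1',1',4a',6'-tetramethyl-3',4',4a',7',8',8a'-hexahydro-1'H-spiro[1,3-dioxolane-2,2'-naphthalen]-7'-ol | CC1=C[C@@]2(C)CCC3(OCCO3)C(C)(C)[C@H]2C[C@H]1O | intermediate
18 | potassium alkoxide of 17 | [K+].CC1=C[C@@]2(C)CCC3(OCCO3)C(C)(C)[C@H]2C[C@H]1[O-] | intermediate
19 | tributyl({[(4a'R,7'R,8a'S)-1',1',4a',6'-tetramethyl-3',4',4a',7',8',8a'-hexahydro-1'H-spiro[1,3-dioxolane-2,2'-naphthalen]-7'-yl]oxy}methyl)stannane | CC1=C[C@@]2(C)CCC3(OCCO3)C(C)(C)[C@H]2C[C@H]1OC[Sn](CCCC)(CCCC)CCCC | intermediate
20 | lithiomethyl ether from 19 | CC1=C[C@@]2(C)CCC3(OCCO3)C(C)(C)[C@H]2C[C@H]1OC[Li] | intermediate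
21 | [(4a'S,5'R,8a'S)-1',1',4a',6'-tetramethyl-3',4',4a',5',8',8a'-hexahydro-1'H-spiro[1,3-dioxolane-2,2'-naphthalen]-5'-yl]methanol | CC1=CC[C@@H]2C(C)(C)C3(OCCO3)CC[C@]2(C)[C@@H]1CO | intermediate
22 | umbelliferone (7-hydroxycoumarin) | O=c1ccc2ccc(O)cc2o1 | starting material
23 | 7-{[(4a'S,5'R,8a'S)-1',1',4a',6'-tetramethyl-3',4',4a',5',8',8a'-hexahydro-1'H-spiro[1,3-dioxolane-2,2'-naphthalen]-5'-yl]methoxy}-2H-chromen-2-one | CC1=CC[C@@H]2C(C)(C)C3(OCCO3)CC[C@]2(C)[C@@H]1COc1ccc2ccc(=O)oc2c1 | intermediate
24 | 7-{[(1R,4aS,8aS)-2,5,5,8a-tetramethyl-6-oxo-1,4,4a,5,6,7,8,8a-octahydronaphthalen-1-yl]methoxy}-2H-chromen-2-one; drimane numbering (5S,9R,10S) | CC1=CC[C@@H]2C(C)(C)C(=O)CC[C@]2(C)[C@@H]1COc1ccc2ccc(=O)oc2c1 | target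

## Step count and least certain steps

Total step count: 13. Longest linear sequence: 13 steps (1 to 24); 4, 9 and 22 enter as purchased compounds.

Step 6 (key step). The most likely failure is heterolysis of the C3–C8 bond without ring closure at C10, or slow rearrangement that leaves the alkoxide open to decomposition, because the new bond creates a quaternary carbon at the methyl-bearing alkene terminus. Fallback: from 10, silylate the tertiary alcohol (TMSOTf, Et3N, CH2Cl2) to the 2-trimethylsilyloxy-2-vinyl bicycle F1. Heat it in decalin (sealed, about 220 °C) so that a neutral siloxy-Cope shift gives the trimethylsilyl enol ether of the octalone F2. Cleave the enol ether with citric acid in MeOH to rejoin the route at 13.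

Step 5. Addition may stall, or may come partly from the wrong face, because the carbonyl lies between two quaternary carbons; the epimeric carbinol cannot rearrange. Fallback: from 8, add the slimmer ethynylmagnesium bromide with CeCl3 in THF to give the 2-ethynyl carbinol F3. Semi-hydrogenate it (H2, Pd/CaCO3 poisoned with Pb(OAc)2, quinoline, EtOAc) to rejoin at 10.

Step 3. Acylation may be slow or poorly selective because the carbinol carbon is neopentylic and buried in the bicycle, and the sense of selection could be the reverse of the size rule. Fallback: from 6, separate the enantiomers by preparative chromatography on a chiral stationary phase (amylose carbamate, CO2/MeOH) and assign them through a crystalline ester; this gives 7 directly and makes no new compound (F0).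

Step 9. Elimination to a diene or incomplete inversion may compete, because the carboxylate must enter at C7 on the ring-A face close to the C4 methyls. Fallback: from 15, oxidise with Dess–Martin periodinane to the C7 enone F4. Reduce it under Luche conditions (NaBH4, CeCl3·7H2O, MeOH, −78 °C), where hydride is expected from the face opposite ring A, to rejoin at 17.

Step 11. Protonation of the carbanion or a [1,2] shift may outrun the [2,3] shift. The reactive half-chair must hold the C7 oxygen pseudoaxial and syn to C4, and the new bond forms next to quaternary C10. Fallback: from 15, which has the C7 oxygen on the other face, esterify with pyridine-2-carboxylic acid (DCC, DMAP) to the C7 picolinate F5. Carry out an anti-SN2' substitution with (isopropoxydimethylsilyl)methylmagnesium chloride and CuBr·SMe2 (THF, −40 °C) to give the C9 (isopropoxydimethylsilyl)methyl compound F6, with C11 anti to the leaving group and the alkene at C7–C8. Tamao oxidation (H2O2, KF, KHCO3, THF/MeOH) then rejoins the route at 21 and also bypasses steps 9 and 10.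

## Further compounds

F1 | step 6 | (1S,2S,4S,7S)-7-(tert-butyldimethylsilyloxy)-1,3,3,5-tetramethyl-2-(trimethylsilyloxy)-2-vinylbicyclo[2.2.2]oct-5-ene | C=C[C@]1(O[Si](C)(C)C)C(C)(C)[C@H]2C[C@H](O[Si](C)(C)C(C)(C)C)[C@]1(C)C=C2C
F2 | step 6 | trimethylsilyl enol ether (C2=C3) of 13 | CC1=C[C@@]2(C)CC=C(O[Si](C)(C)C)C(C)(C)[C@H]2C[C@@H]1O[Si](C)(C)C(C)(C)C
F3 | step 5 | (1S,2S,4S,7S)-7-(tert-butyldimethylsilyloxy)-2-ethynyl-1,3,3,5-tetramethylbicyclo[2.2.2]oct-5-en-2-ol | C#C[C@]1(O)C(C)(C)[C@H]2C[C@H](O[Si](C)(C)C(C)(C)C)[C@]1(C)C=C2C
F0 | step 3 | none | none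
F4 | step 9 | (4a'R,8a'S)-1',1',4a',6'-tetramethyl-3',4',4a',8a'-tetrahydro-1'H-spiro[1,3-dioxolane-2,2'-naphthalen]-7'(8'H)-one | CC1=C[C@@]2(C)CCC3(OCCO3)C(C)(C)[C@H]2CC1=O
F5 | step 11 | (4a'R,7'S,8a'S)-1',1',4a',6'-tetramethyl-3',4',4a',7',8',8a'-hexahydro-1'H-spiro[1,3-dioxolane-2,2'-naphthalen]-7'-yl pyridine-2-carboxylate | CC1=C[C@@]2(C)CCC3(OCCO3)C(C)(C)[C@H]2C[C@@H]1OC(=O)c1ccccn1
F6 | step 11 | isopropoxydimethyl{[(4a'S,5'R,8a'S)-1',1',4a',6'-tetramethyl-3',4',4a',5',8',8a'-hexahydro-1'H-spiro[1,3-dioxolane-2,2'-naphthalen]-5'-yl]methyl}silane | CC1=CC[C@@H]2C(C)(C)C3(OCCO3)CC[C@]2(C)[C@@H]1C[Si](C)(C)OC(C)C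
A1 | alternative 1 | 2,6-dimethyl-1,4-benzoquinone | CC1=CC(=O)C=C(C)C1=O
A2 | alternative 1 | 4-methyl-3-(triisopropylsilyloxy)penta-1,3-diene | C=CC(O[Si](C(C)C)(C(C)C)C(C)C)=C(C)C
A3 | alternative 1 | cis-fused enedione with C3 triisopropylsilyl enol ether | CC1=CC(=O)[C@@H]2C(C)(C)C(O[Si](C(C)C)(C(C)C)C(C)C)=CC[C@]2(C)C1=O
A4 | alternative 2 | 4-methyl-4-[4-methyl-3-(trimethylsilyloxy)pent-3-en-1-yl]cyclohexa-2,5-dien-1-one | CC(C)=C(O[Si](C)(C)C)CCC1(C)C=CC(=O)C=C1
A5 | alternative 2 | cis-fused C3 ketone with C7 enone (C8–C9 alkene) | O=C1C[C@@H]2C(C)(C)C(=O)CC[C@]2(C)C=C1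
A6 | alternative 3 | 5-methoxy-2,4,4-trimethylcyclohexa-2,5-dien-1-one | COC1=CC(=O)C(C)=CC1(C)C
A7 | alternative 3 | tert-butyl({(3E)-5-[(4-methoxybenzyl)oxy]-3-methylpenta-1,3-dien-2-yl}oxy)dimethylsilane | C=C(O[Si](C)(C)C(C)(C)C)/C(C)=C/COCc1ccc(OC)cc1
A8 | alternative 3 | cis-fused cycloadduct with C7 silyl enol ether and ring-A vinylogous ester | CC1=C(O[Si](C)(C)C(C)(C)C)C[C@@H]2C(C)(C)C(OC)=CC(=O)[C@]2(C)[C@@H]1COCc1ccc(OC)cc1
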